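The constants are made up, and the outcome is calculated.

A small charge of X turns a racemate of D and L over with J, and I want to see where X stands at a fixed conversion.

    J + X + L → X + E (k1 = 12 /M²/h)
    X ⇌ G (K2 = 0.47, k2 = 0.14 /h)
    J + X + D → X + Q (k3 = 37 /M²/h)
    J + X → J.X (k4 = 0.072 /M/h)

D 0.30 M; J 0.240 M; X 30 mM; L 0.30 M

1. the form that holds most of the catalyst when 30% of the D and L together are converted (X / J.X / G)
2. its share of the catalyst then
3. apparent order in X when 30% of the D and L together are converted (percent change of the rate of making Q for one percent more X charged)

I write a for the fraction of D still left. Steps of D, of L and of J.X formation all carry the same factor, J times X, so they run on one common clock whatever J and X do in time. The logarithm of the fall of D is therefore 3.08 times that of L, this ratio being the selectivity factor. The asked conversion makes the left fractions of D and L add up to 1.40, and one Newton step from 0.5 gives a = 0.567. The same clock gives the rule I carry: the fraction of the catalyst lost to J.X is ln(1/a) times the loss coefficient, k4 over k3 times the charge of X, which is 6.49%. Here that makes 3.68%.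

If X and G had reached equilibrium, X would hold 65.5%. That assumption is the weak link, so I test it. The pair relaxes at 0.438 /h. J falls to 25.0% of its charge, with a logarithmic mean of 54.1%, and X averages about 84.0%, so the clock needs 4.69 h. That leaves 12.8% of the excess over equilibrium, and I commit to X as the resting state, at 69.5%. At fixed conversion, J and D do not depend on the charge of X. More X leaves the same amount of J.X and shortens the time, which keeps more out of G, so I reckon an order of 1.16.

The forecast says X at 68.5% (66% to 71%), below my share, with order 1.15 (1.08 to 1.22), “leaving free X holding about two-thirds of it”.

The flask gives X at 68.3%, G at 28.0%, J.X at 3.67% and order 1.2, after 5.31 h, longer than my time. At 8.00 d, with J at 0% and 44% of D left, the rule gives 5.33% and the flask holds 5.33% in J.X. The order in this flask stays near one in part because G runs back to X: in the run without that reverse step, the order at the asked conversion goes from 1.2 to 2.6.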